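**Retrosynthetic overview**
- The target is cut in one retrosynthetic operation at the diaryl ether C–O, the lactone C–O and the pyran ring. This gives a prenylated methoxy-p-benzoquinone (ring B) and a symmetric 1,1-dimethylpropargyl ether of methyl 2,4,6-trihydroxybenzoate (ring A).
- Forward, one pot does three things: phenoxide conjugate addition to the quinone, closure of the seven-membered lactone by the new hydroquinone OH onto the methyl ester, and aryl propargyl ether Claisen / oxa-6π closure of the pyran.
- The quinone comes from CAN oxidation of 1,2,4-trimethoxy-3-prenylbenzene, made by ortho-lithiation and prenylation of 1,2,4-trimethoxybenzene.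
- The propargyl ether comes from selective 4-O-alkylation of methyl 2,4,6-trihydroxybenzoate.
- Ring order: both benzene rings are bought; the dioxepinone ring forms first and the pyran ring second, in the same operation.

Assumption: the target SMILES has no stereocentre and no E/Z-defined double bond, so the compound is achiral and no enantiocontrol is needed.

**Step 1**
Reactants: 1 1,2,4-trimethoxybenzene
Product: 3 1,2,4-trimethoxy-3-(3-methylbut-2-en-1-yl)benzene, via 2,3,6-trimethoxyphenyllithium 2 (not isolated)
Conditions: n-BuLi (1.1 equiv), THF, 0 °C → rt; prenyl bromide (1.2 equiv), −78 °C → rt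
Reagents that add atoms: prenyl bromide (1-bromo-3-methylbut-2-ene), CC(C)=CCBr
Why: Directed ortho-metalation removes the C3–H flanked by two OMe groups, and the hindered aryllithium alkylates prenyl bromide at its primary carbon (SN2) to give the linear prenyl group; no stereocentre is formed.

**Step 2**
Reactants: 3 1,2,4-trimethoxy-3-(3-methylbut-2-en-1-yl)benzene
Product: 4 2-methoxy-3-(3-methylbut-2-en-1-yl)-1,4-benzoquinone
Conditions: CAN (2.5 equiv), MeCN/H2O 2:1, 0 °C, 15 min
Reagents that add atoms: water, O
Why: CAN oxidative demethylation of the para-dimethoxy pair gives the p-quinone (carbonyl oxygens from water), the electron-rich arene being oxidised far faster than the trisubstituted alkene; no stereocentre is formed.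

**Step 3**
Reactants: 5 methyl 2,4,6-trihydroxybenzoate
Product: 6 methyl 2,6-dihydroxy-4-[(2-methylbut-3-yn-2-yl)oxy]benzoate
Conditions: 3-chloro-3-methylbut-1-yne (1.5 equiv), K2CO3 (1.1 equiv), KI (cat.), CuI (cat.), acetone, 50 °C
Reagents that add atoms: 3-chloro-3-methylbut-1-yne, CC(C)(Cl)C#C
Why: In this copper-assisted propargylic Williamson etherification only the 4-OH (para to the ester, not hydrogen-bonded, most acidic) is deprotonated and O-alkylated, leaving the two chelated ortho-OH groups free; no stereocentre is formed.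

**Step 4**
Reactants: 4 2-methoxy-3-(3-methylbut-2-en-1-yl)-1,4-benzoquinone; 6 methyl 2,6-dihydroxy-4-[(2-methylbut-3-yn-2-yl)oxy]benzoate
Product: 11 Garcinisidone B, via hydroquinone diaryl ether 7 (not isolated), via propargyloxy depsidone 8 (not isolated), via allenylphenol depsidone 9 (not isolated), via ortho-quinone methide 10 (not isolated)
Conditions: 6 (1.1 equiv), Cs2CO3 (0.2 equiv), degassed diglyme (0.02 M), 4 added slowly, 0 °C → rt, N2; then 145 °C, N2 sweep (−MeOH)
Reagents that add atoms: none
Why: Proposed new method: the phenoxide of 6 (two equivalent OH groups, so no site issue) adds through oxygen to C5 of quinone 4, the carbon β to the carbonyl that is not part of the vinylogous ester and para to OMe, where thiols and amines add to 2-methoxybenzoquinones, and aromatisation gives hydroquinone 7 redox-neutrally (closest known types: base-mediated aryloxylation of quinones and phenoxide addition–elimination on haloquinones); the hydroquinone OH flanked by the prenyl group and the new aryloxy group is the only one placed to close the seven-membered lactone on the methyl ester (base-catalysed transesterification as in depsidone lactonisation, driven by distilling methanol) to give 8; heating then triggers the known aryl 1,1-dimethylpropargyl ether Claisen rearrangement, directed to the carbon next to the chelated OH by hydrogen-bond bond fixation (9), followed by 1,5-H shift from the non-chelated OH (10) and oxa-6π electrocyclisation to the 2,2-dimethylpyran; two rings form in one pot and no stereocentre is created.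

**Compound list**
1 | 1,2,4-trimethoxybenzene | COc1ccc(OC)c(OC)c1 | starting material
2 | 2,3,6-trimethoxyphenyllithium (not isolated) | [Li]c1c(OC)ccc(OC)c1OC | intermediate
3 | 1,2,4-trimethoxy-3-(3-methylbut-2-en-1-yl)benzene | COc1ccc(OC)c(CC=C(C)C)c1OC | intermediate
4 | 2-methoxy-3-(3-methylbut-2-en-1-yl)-1,4-benzoquinone | COC1=C(CC=C(C)C)C(=O)C=CC1=O | intermediate
5 | methyl 2,4,6-trihydroxybenzoate | COC(=O)c1c(O)cc(O)cc1O | starting material
6 | methyl 2,6-dihydroxy-4-[(2-methylbut-3-yn-2-yl)oxy]benzoate | COC(=O)c1c(O)cc(OC(C)(C)C#C)cc1O | intermediate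
7 | methyl 2-[2,5-dihydroxy-4-methoxy-3-(3-methylbut-2-en-1-yl)phenoxy]-6-hydroxy-4-[(2-methylbut-3-yn-2-yl)oxy]benzoate (hydroquinone diaryl ether, not isolated) | COC(=O)c1c(O)cc(OC(C)(C)C#C)cc1Oc1cc(O)c(OC)c(CC=C(C)C)c1O | intermediate
8 | 1,7-dihydroxy-8-methoxy-3-[(2-methylbut-3-yn-2-yl)oxy]-9-(3-methylbut-2-en-1-yl)-11H-dibenzo[b,e][1,4]dioxepin-11-one (propargyloxy depsidone, not isolated) | COc1c(O)cc2c(c1CC=C(C)C)OC(=O)c1c(O)cc(OC(C)(C)C#C)cc1O2 | intermediate
9 | 1,3,7-trihydroxy-8-methoxy-2-(3-methylbuta-1,2-dien-1-yl)-9-(3-methylbut-2-en-1-yl)-11H-dibenzo[b,e][1,4]dioxepin-11-one (allenylphenol depsidone, not isolated) | COc1c(O)cc2c(c1CC=C(C)C)OC(=O)c1c(O)c(C=C=C(C)C)c(O)cc1O2 | intermediate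
10 | 1,7-dihydroxy-8-methoxy-2-(3-methylbut-2-en-1-ylidene)-9-(3-methylbut-2-en-1-yl)dibenzo[b,e][1,4]dioxepine-3,11(2H)-dione (ortho-quinone methide, not isolated) | COc1c(O)cc2c(c1CC=C(C)C)OC(=O)C1=C(O)C(=CC=C(C)C)C(=O)C=C1O2 | intermediate
11 | Garcinisidone B: depsidone whose acyl ring carries OH ortho to the lactone C=O and a 2,2-dimethyl-2H-pyran fused through the carbon next to that OH and the oxygen para to the C=O; the other ring carries, from the lactone-oxygen carbon round to the ether-oxygen carbon, prenyl, OMe, OH and H | COc1c(O)cc2c(c1CC=C(C)C)OC(=O)c1c(cc3c(c1O)C=CC(C)(C)O3)O2 | target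

**Totals**
Total step count: 4. Longest linear sequence: 3 steps (1 → 3 → 4 → 11); the second branch (5 → 6) is one step and joins in step 4.

**Steps most likely to fail, with fallbacks**

Step 4 (highest risk). The phenoxide may attack the quinone through carbon, the base may isomerise the prenylquinone, or quinone/hydroquinone redox exchange may scramble the adduct. The fallback sets out from 3 (with 6 as partner) and comes back at 7. Brominate 3 with NBS in MeCN at 0 °C at the ring position para to the 2-OMe group to give 1-bromo-2,4,5-trimethoxy-3-(3-methylbut-2-en-1-yl)benzene F1. Oxidise this with CAN to 5-bromo-2-methoxy-3-(3-methylbut-2-en-1-yl)-1,4-benzoquinone F2. Let the phenoxide of 6 (K2CO3, MeCN, rt) displace bromide by addition–elimination to give methyl 2-hydroxy-6-{[4-methoxy-5-(3-methylbut-2-en-1-yl)-3,6-dioxocyclohexa-1,4-dien-1-yl]oxy}-4-[(2-methylbut-3-yn-2-yl)oxy]benzoate F3. Reduce this with aqueous Na2S2O4 to hydroquinone 7, which is then heated with catalytic Cs2CO3 as in the second half of step 4.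

Step 3. Over-alkylation, C-alkylation of the phloroglucinol ring or premature Claisen rearrangement may occur. The fallback sets out from 5 and comes back at 11. Condense 5 with 3-methylbut-2-enal (EDDA cat., toluene, 100 °C; Knoevenagel-type condensation and oxa-6π closure through the non-chelated 4-OH) to give methyl 5,7-dihydroxy-2,2-dimethyl-2H-chromene-6-carboxylate F4. Treat this with quinone 4 and catalytic Cs2CO3 in degassed diglyme (rt, then 120 °C). The less hindered 7-OH adds to give methyl 7-[2,5-dihydroxy-4-methoxy-3-(3-methylbut-2-en-1-yl)phenoxy]-5-hydroxy-2,2-dimethyl-2H-chromene-6-carboxylate F5, which is not isolated and lactonises to 11.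

Step 2. CAN may give ortho-quinone from the adjacent dimethoxy pair or attack the prenyl alkene. The fallback sets out from 3 and comes back at 4. Anodic oxidation of 3 (Pt anode, KOH/MeOH, 0 °C, constant current) gives the quinone bisketal 1,3,3,6,6-pentamethoxy-2-(3-methylbut-2-en-1-yl)cyclohexa-1,4-diene F6. Mild hydrolysis (1% aqueous oxalic acid, acetone, rt) gives quinone 4 with no cerium(IV) present.

**Further compounds**
F1 | step 4 | 1-bromo-2,4,5-trimethoxy-3-(3-methylbut-2-en-1-yl)benzene | COc1cc(Br)c(OC)c(CC=C(C)C)c1OC
F2 | step 4 | 5-bromo-2-methoxy-3-(3-methylbut-2-en-1-yl)-1,4-benzoquinone | COC1=C(CC=C(C)C)C(=O)C(Br)=CC1=O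
F3 | step 4 | methyl 2-hydroxy-6-{[4-methoxy-5-(3-methylbut-2-en-1-yl)-3,6-dioxocyclohexa-1,4-dien-1-yl]oxy}-4-[(2-methylbut-3-yn-2-yl)oxy]benzoate | COC(=O)c1c(O)cc(OC(C)(C)C#C)cc1OC1=CC(=O)C(OC)=C(CC=C(C)C)C1=O
F4 | step 3 | methyl 5,7-dihydroxy-2,2-dimethyl-2H-chromene-6-carboxylate | COC(=O)c1c(O)cc2OC(C)(C)C=Cc2c1O
F5 | step 3 | methyl 7-[2,5-dihydroxy-4-methoxy-3-(3-methylbut-2-en-1-yl)phenoxy]-5-hydroxy-2,2-dimethyl-2H-chromene-6-carboxylate | COC(=O)c1c(O)c2C=CC(C)(C)Oc2cc1Oc1cc(O)c(OC)c(CC=C(C)C)c1O
F6 | step 2 | 1,3,3,6,6-pentamethoxy-2-(3-methylbut-2-en-1-yl)cyclohexa-1,4-diene | COC1=C(CC=C(C)C)C(OC)(OC)C=CC1(OC)OC
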